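**Plan**
- Retrosynthesis cuts, in order: the three O–CH3 bonds; ring D (the lactone C–O bond at C2 and the exocyclic C1=C bond), back to a 2-hydroxy-1,4-quinone and 4-methoxyphenylacetic acid; the ring C bond between C4 and furan carbon C4a; the bond from the four-membered ring to benzofuran C3; the squarate–phenyl bond (dibenzofuran numbering throughout).
- Enabling feature: ring C is a fully substituted carbocycle with oxygen on C1, C2 and C4 (C1 and C4 para), phenyl on C3 between two oxygenated carbons, and its last edge C4a–C9b is the C2–C3 bond of furan ring B. This is the atom map of a squarate-derived 4-(benzofuran-3-yl)-4-hydroxycyclobutenone.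
- Forward: furan ring B is built onto 3,4-dimethoxyphenol (ring A); the four-membered ring comes from diisopropyl squarate; ring C closes by thermal ring expansion; ring D by Perkin-type annulation; the methyl ethers are cleaved last.
- Stereochemistry: the target has no stereocentre; the ring D alkene geometry is fixed by the ring.

Key step: step 6

Assumption: the target is achiral, so every stereogenic intermediate is carried as a racemate; phenyllithium and iPrMgCl·LiCl are used as purchased solutions.

**Step 1**
Reactants: 1 diisopropyl squarate; 2 phenyllithium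
Product: 5 3-isopropoxy-4-phenylcyclobut-3-ene-1,2-dione, via lithium alkoxide adduct 3 (not isolated), via trifluoroacetate ester 4 (not isolated)
Conditions: PhLi (1.05 equiv), THF, −78 °C; (CF3CO)2O, −78 °C; H2O work-up
Reagents that add atoms: water, O
Why: Phenyllithium adds 1,2 to one of the two equivalent squarate carbonyls, and trifluoroacetylation of the alkoxide followed by ionisation and hydrolytic loss of propan-2-ol on work-up (the standard squarate-to-cyclobutenedione sequence) should unveil the 3-alkoxy-4-aryl dione.

**Step 2**
Reactants: 6 3,4-dimethoxyphenol; 7 bromoacetaldehyde diethyl acetal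
Product: 8 4-(2,2-diethoxyethoxy)-1,2-dimethoxybenzene
Conditions: K2CO3, DMF, 110 °C
Reagents that add atoms: none
Why: Williamson ether synthesis, in which the phenoxide displaces the primary bromide by SN2 while the acetal is inert to base.

**Step 3**
Reactants: 8 4-(2,2-diethoxyethoxy)-1,2-dimethoxybenzene
Product: 9 5,6-dimethoxybenzofuran
Conditions: polyphosphoric acid, toluene, reflux
Reagents that add atoms: none
Why: Acid-mediated cyclodehydration (intramolecular Friedel–Crafts attack of the arene on the acetal-derived oxocarbenium ion, then loss of the second ethanol) should close furan ring B at the position para to the 3-methoxy group, which is more activated and far less hindered than the position between the two oxygens, giving the 5,6-dimethoxy isomer.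

**Step 4**
Reactants: 9 5,6-dimethoxybenzofuran
Product: 11 3-bromo-5,6-dimethoxybenzofuran, via trans-dibromide 10 (not isolated)
Conditions: Br2 (1.0 equiv), CH2Cl2, −78 °C; evaporate; KOH, EtOH, 0 °C to reflux
Reagents that add atoms: bromine, BrBr
Why: Classical addition–elimination route to 3-bromobenzofurans, in which anti addition of bromine to the enol-ether C2=C3 bond at −78 °C should outrun substitution on the dimethoxybenzene ring and KOH then removes HBr by loss of the oxygen-activated C2 bromide and the C3 proton, leaving bromine on C3.

**Step 5**
Reactants: 11 3-bromo-5,6-dimethoxybenzofuran; 5 3-isopropoxy-4-phenylcyclobut-3-ene-1,2-dione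
Product: 13 racemic 4-(5,6-dimethoxybenzofuran-3-yl)-4-hydroxy-3-isopropoxy-2-phenylcyclobut-2-en-1-one, via arylmagnesium chloride 12 (not isolated)
Conditions: iPrMgCl·LiCl, THF, 0 °C to rt; then 5, THF, −78 °C; aq NH4Cl
Reagents that add atoms: none
Why: Bromine–magnesium exchange gives a 3-magnesiated benzofuran that resists ring opening better than its lithium counterpart, and its Grignard 1,2-addition goes to the ketone-like carbonyl next to the isopropoxy carbon rather than to the vinylogous ester carbonyl next to the phenyl carbon, which fixes the substitution pattern; the carbinol centre forms racemic and is destroyed in step 6.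

**Step 6**
Reactants: 13 racemic 4-(5,6-dimethoxybenzofuran-3-yl)-4-hydroxy-3-isopropoxy-2-phenylcyclobut-2-en-1-one
Product: 16 2-isopropoxy-7,8-dimethoxy-3-phenyldibenzofuran-1,4-diol, via dienylketene 14 (not isolated), via cyclohexadienone 15 (not isolated)
Conditions: degassed p-xylene, 138 °C, Ar
Reagents that add atoms: none
Why: Thermal conrotatory 4π ring opening of the cyclobutenone C1–C4 bond, with the C4 hydroxyl rotating outward as donor substituents do, should give (Z)-dienylketene 14 with the benzofuranyl group cis to the ketene. The ketene carbon then bonds to benzofuran C2 in a thermal disrotatory 6π electrocyclization across the ketene C=C, the enol C=C and the furan C2=C3 bond, which closes ring C (the six-membered carbocycle) as dienone 15. A proton shift from C4a to oxygen aromatises ring C to the hydroquinone and makes the sequence irreversible. The closest known reaction type is the Moore rearrangement of 4-aryl- and 4-heteroaryl-4-hydroxycyclobutenones to annulated hydroquinones. The one stereocentre that appears (C4a of 15) is transient and racemic, so nothing has to be controlled there. The step needs regioselectivity only: closure can use furan C2 alone, because attack at C3a would destroy the benzene ring with no path back to aromaticity, and phenyl and isopropoxy keep the places fixed in step 5, phenyl between the new C4 phenol and the isopropoxy carbon.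

**Step 7**
Reactants: 16 2-isopropoxy-7,8-dimethoxy-3-phenyldibenzofuran-1,4-diol
Product: 17 2-isopropoxy-7,8-dimethoxy-3-phenyldibenzofuran-1,4-dione
Conditions: Ag2O, Et2O, rt
Reagents that add atoms: none
Why: Ag2O is the usual mild two-electron oxidant for converting Moore hydroquinones into p-quinones and leaves the methyl and isopropyl ethers untouched.

**Step 8**
Reactants: 17 2-isopropoxy-7,8-dimethoxy-3-phenyldibenzofuran-1,4-dione
Product: 18 2-hydroxy-7,8-dimethoxy-3-phenyldibenzofuran-1,4-dione
Conditions: BCl3, CH2Cl2, −78 to 0 °C; H2O
Reagents that add atoms: none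
Why: Lewis acid ether cleavage, in which BCl3 chelated between the C1 carbonyl and the C2 oxygen expels the secondary isopropyl group as 2-chloropropane at low temperature, conditions under which the two aryl methyl ethers should survive.

**Step 9**
Reactants: 18 2-hydroxy-7,8-dimethoxy-3-phenyldibenzofuran-1,4-dione; 19 4-methoxyphenylacetic acid
Product: 22 tri-O-methyl ether of the target, via mixed anhydride 20 (not isolated), via aryl acetate ester 21 (not isolated)
Conditions: 19 (excess), Ac2O, NaOAc, 130 °C
Reagents that add atoms: none
Why: Perkin-type lactone annulation known for hydroxyquinones and arylacetic acids, in which the acidic C2 hydroxyl is acylated by mixed anhydride 20 and the aryl-activated methylene of ester 21 then condenses in an intramolecular aldol reaction with the only carbonyl in reach (C1, 5-exo-trig), dehydration by acetic anhydride giving ring D and the fully conjugated quinone methide.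

**Step 10**
Reactants: 22 tri-O-methyl ether of the target
Product: 23 target CNP0139113.0
Conditions: BBr3 (excess), CH2Cl2, −78 °C to rt; H2O
Reagents that add atoms: none
Why: BBr3-mediated demethylation of aryl methyl ethers (bromide attacks the methyl group of the boron-complexed ether) should free the catechol and the phenol, while the lactone and ketone only complex reversibly and are released on aqueous work-up.

**Compound list**
1 | diisopropyl squarate (3,4-diisopropoxycyclobut-3-ene-1,2-dione) | CC(C)OC1=C(OC(C)C)C(=O)C1=O | starting material
2 | phenyllithium | [Li]c1ccccc1 | starting material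
3 | lithium 2,3-diisopropoxy-4-oxo-1-phenylcyclobut-2-en-1-olate (racemic) | [Li+].[O-]C1(c2ccccc2)C(OC(C)C)=C(OC(C)C)C1=O | intermediate
4 | 2,3-diisopropoxy-4-oxo-1-phenylcyclobut-2-en-1-yl trifluoroacetate (racemic) | O=C(OC1(c2ccccc2)C(OC(C)C)=C(OC(C)C)C1=O)C(F)(F)F | intermediate
5 | 3-isopropoxy-4-phenylcyclobut-3-ene-1,2-dione | CC(C)OC1=C(c2ccccc2)C(=O)C1=O | intermediate
6 | 3,4-dimethoxyphenol | COc1ccc(O)cc1OC | starting material
7 | bromoacetaldehyde diethyl acetal (2-bromo-1,1-diethoxyethane) | CCOC(CBr)OCC | starting material
8 | 4-(2,2-diethoxyethoxy)-1,2-dimethoxybenzene | CCOC(COc1ccc(OC)c(OC)c1)OCC | intermediate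
9 | 5,6-dimethoxybenzofuran | COc1cc2ccoc2cc1OC | intermediate
10 | trans-2,3-dibromo-5,6-dimethoxy-2,3-dihydrobenzofuran (racemic; one enantiomer drawn) | Br[C@H]1Oc2cc(OC)c(OC)cc2[C@@H]1Br | intermediate
11 | 3-bromo-5,6-dimethoxybenzofuran | COc1cc2c(Br)coc2cc1OC | intermediate
12 | (5,6-dimethoxybenzofuran-3-yl)magnesium chloride (LiCl complex) | COc1cc2c([Mg]Cl)coc2cc1OC | intermediate
13 | racemic 4-(5,6-dimethoxybenzofuran-3-yl)-4-hydroxy-3-isopropoxy-2-phenylcyclobut-2-en-1-one | O=C1C(c2ccccc2)=C(OC(C)C)C1(O)c1coc2cc(OC)c(OC)cc12 | intermediate
14 | (Z)-4-(5,6-dimethoxybenzofuran-3-yl)-4-hydroxy-3-isopropoxy-2-phenylbuta-1,3-dien-1-one (dienylketene) | O=C=C(c1ccccc1)/C(OC(C)C)=C(/O)c1coc2cc(OC)c(OC)cc12 | intermediate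
15 | 1-hydroxy-2-isopropoxy-7,8-dimethoxy-3-phenyl-4aH-dibenzofuran-4-one (racemic) | O=C1C(c2ccccc2)=C(OC(C)C)C(O)=C2c3cc(OC)c(OC)cc3OC12 | intermediate
16 | 2-isopropoxy-7,8-dimethoxy-3-phenyldibenzofuran-1,4-diol | Oc1c(-c2ccccc2)c(OC(C)C)c(O)c2c1oc1cc(OC)c(OC)cc12 | intermediate
17 | 2-isopropoxy-7,8-dimethoxy-3-phenyldibenzofuran-1,4-dione | O=C1C(c2ccccc2)=C(OC(C)C)C(=O)c2c1oc1cc(OC)c(OC)cc12 | intermediate
18 | 2-hydroxy-7,8-dimethoxy-3-phenyldibenzofuran-1,4-dione | O=C1C(c2ccccc2)=C(O)C(=O)c2c1oc1cc(OC)c(OC)cc12 | intermediate
19 | 4-methoxyphenylacetic acid | COc1ccc(CC(=O)O)cc1 | starting material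
20 | acetic 4-methoxyphenylacetic anhydride | COc1ccc(CC(=O)OC(C)=O)cc1 | intermediate
21 | 7,8-dimethoxy-1,4-dioxo-3-phenyl-1,4-dihydrodibenzofuran-2-yl (4-methoxyphenyl)acetate | COc1ccc(CC(=O)OC2=C(c3ccccc3)C(=O)c3oc4cc(OC)c(OC)cc4c3C2=O)cc1 | intermediate
22 | tri-O-methyl ether of the target: 7,8-dimethoxy-3-phenyldibenzofuran-4-one carrying lactone ring D across C1–C2, O2–C(=O)–C(4-methoxyphenyl)=C1 | O=C1OC2=C(c3ccccc3)C(=O)c3oc4cc(OC)c(OC)cc4c3C2=C1c1ccc(OC)cc1 | intermediate
23 | target CNP0139113.0: 7,8-dihydroxy-3-phenyldibenzofuran-4-one carrying lactone ring D across C1–C2, O2–C(=O)–C(4-hydroxyphenyl)=C1 | O=C1OC2=C(c3ccccc3)C(=O)c3oc4cc(O)c(O)cc4c3C2=C1c1ccc(O)cc1 | target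

**Step count**
Total: 10 steps. Longest linear sequence: 9 steps (6 to 23, steps 2–10); the squarate branch (step 1) joins at step 5.

**Steps most likely to fail**

Step 5. The bromine–magnesium exchange may be slow on the electron-rich ring, and the 3-metalated benzofuran may fragment by ring opening to a 2-alkynylphenoxide before it meets the dione. The fallback sets out from 11 and comes back at 13. Stannylation of 11 with Me3SnSnMe3 and Pd(PPh3)4 in toluene at 100 °C would give the purifiable, storable (5,6-dimethoxybenzofuran-3-yl)trimethylstannane F1. Tin–lithium exchange with MeLi in THF at −100 °C, where ring opening is suppressed, followed within minutes by dione 5 and an NH4Cl quench, should then deliver 13.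

Step 9. O-Acetylation by the solvent may compete with arylacetylation, and aldol closure onto the C1 carbonyl may be sluggish because that carbonyl is deactivated as a vinylogous ester of the furan oxygen. The fallback sets out from 18 and comes back at 22. Acylation of 18 with 4-methoxyphenylacetyl chloride (Et3N, catalytic DMAP, CH2Cl2, 0 °C) would give ester 21 as an isolated compound with no acetate competitor. Soft enolisation with TiCl4 and Et3N (CH2Cl2, −78 to 0 °C) should drive the intramolecular aldol addition onto the titanium-activated C1 carbonyl to give the β-hydroxy lactone F2. Acid-catalysed dehydration (catalytic p-TsOH, toluene, 60 °C) would then form 22.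

Step 10. The Lewis acid may open the enol lactone or deliver bromide to the quinone methide, and cleavage of three ethers may stop short. The fallback sets out from 17 and comes back at 23; it moves all dealkylation ahead of lactone formation so that ring D never meets BBr3. Treatment of 17 with BBr3 (CH2Cl2, −78 °C to rt) should remove the isopropyl and both methyl groups to give 2,7,8-trihydroxy-3-phenyldibenzofuran-1,4-dione F3. Perkin-type annulation of F3 with 4-hydroxyphenylacetic acid in Ac2O with NaOAc at 130 °C, with acetylation of the three phenols in the same flask, would give the triacetate of the target F4. Mild transesterification (HCl in MeOH, rt) should then release 23.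

**Further compounds**
F1 | step 5 | (5,6-dimethoxybenzofuran-3-yl)trimethylstannane | COc1cc2c([Sn](C)(C)C)coc2cc1OC
F2 | step 9 | β-hydroxy lactone: aldol adduct of ester 21 with hydroxyl on C1 and 4-methoxyphenyl on the lactone α-carbon (racemic mixture of diastereomers) | O=C1OC2=C(c3ccccc3)C(=O)c3oc4cc(OC)c(OC)cc4c3C2(O)C1c1ccc(OC)cc1
F3 | step 10 | 2,7,8-trihydroxy-3-phenyldibenzofuran-1,4-dione | O=C1C(c2ccccc2)=C(O)C(=O)c2c1oc1cc(O)c(O)cc12
F4 | step 10 | triacetate of the target (acetoxy groups on C7, C8 and the 4-position of the aryl ring) | O=C1OC2=C(c3ccccc3)C(=O)c3oc4cc(OC(C)=O)c(OC(C)=O)cc4c3C2=C1c1ccc(OC(C)=O)cc1
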